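The runs were computed with constants of no real substance, noise included.

Each flask is read at 50 h, 5.00 times the last west reading, so I need to know what the west curve means beyond its end.

| setting | west | midnight | dawn | spring | summer |
|---|---|---|---|---|---|
| starting material | 20 mM | 20 mM | 20 mM | 20 mM | 20 mM |
| partner | 2 equiv | 2.00 equiv | 2.00 equiv | 2.00 equiv | 2.00 equiv |
| second reagent | 2.2 equiv | 1.50 equiv | 1.50 equiv | 1.50 equiv | 1.50 equiv |
| third reagent | 1 equiv | 1.00 equiv | 1.00 equiv | 1.00 equiv | 1.00 equiv |
| temperature | 20 °C | 20 °C | −5 °C | −30 °C |  |
| remark | run made earlier |  |  |  | at −30 °C until 40 h, from then on at 20 °C |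
| time |  | 50 h | 50 h | 50 h | 50 h |

The new recipes keep partner at 2.00 equiv but cut second reagent from 2.2 equiv to 1.50 equiv. Temperature moves too, but the west run shows nothing of that.

west run (percent of the starting material charged)

| time / h | intermediate A / % | target / % |
|---|---|---|
| 0.833 | 14 | 0 |
| 2.50 | 26 | 0 |
| 5.00 | 29 | 0 |
| 8.00 | 29 | 0 |
| 10.0 | 28 | 0 |

(standard deviation of a reading: 1.5 percentage points)

- the earlier runs do not show what temperature does; that part of a forecast is a guess
- a reading or a percentage of target counts all its forms, free or not

In the west run intermediate A stands at 29% by 5.00 h, with target at 0%. So I read the plateau as a split: starting material divides between intermediate A and a rival path that neither column shows. I guess that the rival step consumes second reagent. The plateau, with its scatter of 1.5 percentage points, then gives 0.449 for the selectivity factor, the ratio of intermediate A to the rival's share divided by the ratio of partner to second reagent.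

So at 1.50 equiv of second reagent and 20 °C the two branches stand at 0.599 to one, and the partner branch takes 37.5% of the starting material. That is my estimate of what enters intermediate A in the midnight flask. For the colder flasks the factor is a guess.

1. the flask that comes out highest in amount of intermediate A, in percent of the starting material charged, or "all alike" when all lie within 1.5 percentage points (midnight / dawn / spring / summer / all alike)
2. intermediate A at the end, in percent of the starting material charged, midnight
3. intermediate A at the end, in percent of the starting material charged, dawn
4. intermediate A at the end, in percent of the starting material charged, spring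
5. intermediate A at the end, in percent of the starting material charged, summer

The forecast differs: it puts summer highest, with 19% for midnight, 26% for dawn, 7% for spring and 27% for summer. Its ground is “So A is either a partial-yield or equilibrium-limited product, or it slowly drains away”. My midnight share lies above its figure.

The flasks give 30.3% for midnight, 44.0% for dawn, 17.9% for spring and 41.0% for summer, so dawn comes highest.

    starting material + partner → intermediate A (k = 0.110 L mol⁻¹ min⁻¹, Ea = 48.0 kJ mol⁻¹)
    second reagent + intermediate A → intermediate B (k = 0.00570 L mol⁻¹ min⁻¹, Ea = 62.0 kJ mol⁻¹)
    third reagent + intermediate B → target (k = 0.0490 L mol⁻¹ min⁻¹, Ea = 65.0 kJ mol⁻¹)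
    starting material + second reagent → side product A (k = 0.250 L mol⁻¹ min⁻¹, Ea = 56.0 kJ mol⁻¹)
    intermediate B → decomposed reagent (k = 8.40 × 10⁻⁴ min⁻¹, Ea = 91.0 kJ mol⁻¹)
    intermediate B → side product B (k = 3.70 × 10⁻⁴ min⁻¹, Ea = 92.0 kJ mol⁻¹)
    starting material + target ⇌ idle adduct, settled at all times (K = 69.0 L mol⁻¹, ΔH = 7.00 kJ mol⁻¹)
    (constants at 20 °C)

At the end of the midnight flask, with starting material at 0%, side product A holds 59.8%, which leaves 40.2% for the partner branch against the 37.5% carried from west. In the spring flask at −30 °C, just after the start, starting material enters intermediate A 1.2 times as fast as side product A, twice the 0.599 reckoned from west for the same charges at 20 °C. With the factor raised by that same ratio, the neighbour of spring with 6.00 equiv of second reagent reckons at 0.288; it ends with partner at 93.0% and second reagent at 91.9% of their charges, holding 14.0% intermediate A to 48.5% side product A, a ratio of 0.289.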